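**Retrosynthetic overview**
- Feature: on ring A the oxygens at C5 and C8 are para. Ring A can therefore be taken back to a 5,8-quinone, in which C8a, the unsubstituted carbon beside the acyl-bearing C4a, is the electrophile that receives O1.
- Endgame: target ⇒ 3-O-benzyl ether (hydrogenolysis) ⇒ 5,8-hydroquinone (methylation of the free 8-OH, since the 5-OH is hydrogen-bonded to C4=O) ⇒ flavone-5,8-quinone (reduction).
- Key disconnection O1–C8a: the quinone comes from an open 2-benzyloxy-1,3-diketone with a 2,4,5-trimethoxyphenyl ring A. One electrolysis carries out anodic oxidative demethylation, oxa-Michael closure and re-oxidation.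
- Diketone ⇒ C-acylation of the 2-benzyloxy-1-arylethanone with 3,4,5-trimethoxybenzoyl chloride. Ketone ⇒ 2,4,5-trimethoxyphenyllithium plus the Weinreb amide of benzyloxyacetic acid, so that no Lewis acid can decarbonylate the alkoxyacetyl chloride or strip the benzyl group.
- Ring order: rings A and B are bought as arenes. Ring C is the only ring made, and it is closed in step 4.

Key step: step 4

Remark: the target has no stereocentre. The central carbon of the diketone is a labile racemic centre that disappears on ring closure. The working potential of the electrolysis is to be fixed by cyclic voltammetry of the diketone before the preparative run.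

**Step 1**
Reactants: 1 benzyloxyacetyl chloride
Product: 2 2-(benzyloxy)-N-methoxy-N-methylacetamide
Conditions: MeNH(OMe)·HCl, K2CO3, CH2Cl2–H2O, 0 °C to rt
Reagents that add atoms: N,O-dimethylhydroxylamine hydrochloride, CNOC.Cl
Why: Schotten–Baumann-type N-acylation of the hydroxylamine by the acid chloride under biphasic carbonate buffering is fast and leaves the benzyl ether untouched.

**Step 2**
Reactants: 3 1-bromo-2,4,5-trimethoxybenzene; 2 2-(benzyloxy)-N-methoxy-N-methylacetamide
Product: 5 2-(benzyloxy)-1-(2,4,5-trimethoxyphenyl)ethan-1-one, via 2,4,5-trimethoxyphenyllithium 4 (not isolated)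
Conditions: n-BuLi, THF, −78 °C; then 2, −78 to 0 °C; 1 M HCl quench
Reagents that add atoms: none
Why: Bromine–lithium exchange fixes the metal at the required ring carbon and the Weinreb ketone synthesis stops at the ketone, so the Lewis acids of a Friedel–Crafts acylation, which decarbonylate alkoxyacetyl chlorides and cleave benzyl ethers, are avoided.

**Step 3**
Reactants: 5 2-(benzyloxy)-1-(2,4,5-trimethoxyphenyl)ethan-1-one; 6 3,4,5-trimethoxybenzoyl chloride
Product: 8 2-(benzyloxy)-1-(2,4,5-trimethoxyphenyl)-3-(3,4,5-trimethoxyphenyl)propane-1,3-dione (racemic), via lithium Z-enolate 7 (not isolated)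
Conditions: LiN(SiMe3)2 (2.1 equiv), THF, −78 °C; then 6, −78 to 0 °C; 1 M HCl quench
Reagents that add atoms: none
Why: Claisen-type C-acylation of the chelated lithium enolate with an aroyl chloride, in which the second equivalent of base turns the more acidic diketone into its enolate as it forms, driving the reaction to the C-acyl product and shielding it from a second acylation.

**Step 4**
Reactants: 8 2-(benzyloxy)-1-(2,4,5-trimethoxyphenyl)-3-(3,4,5-trimethoxyphenyl)propane-1,3-dione
Product: 11 3-(benzyloxy)-7-methoxy-2-(3,4,5-trimethoxyphenyl)-4H-chromene-4,5,8-trione, via acylquinone 9 (not isolated), via 5,8-hydroquinone 10 (not isolated)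
Conditions: graphite-felt anode, Pt cathode, divided cell (Nafion membrane), 0.1 M LiClO4, MeCN–H2O 4:1, controlled potential at the first wave of 8 (about +1.3 V vs Ag/AgCl, set by cyclic voltammetry), 4 F/mol, 0 °C to rt
Reagents that add atoms: water, O
Why: Proposed new method: ring A of 8 is the only ring with a para-dimethoxy pair and should give the first anodic wave; its radical cation takes up water at the methoxy-bearing carbons C2 and C5 (aryl numbering), and loss of two electrons, two protons and two methanol gives acylquinone 9. The acid set free in the anolyte enolises the diketone, and the enol oxygen on the ring B side adds to the unsubstituted quinone carbon beside the acyl-bearing carbon (the future C8a), which is the beta position of both the side-chain ketone and a ring carbonyl, so that O1–C8a is formed and ring C is closed in a 6-endo-trig oxa-Michael mode. Tautomerisation gives hydroquinone 10, which is oxidised far more easily than 8 and therefore gives up two more electrons at the working potential to end as trione 11, four electrons in all, while any 9 that is reduced by redox exchange with 10 is simply re-oxidised. The closest known reaction types are the anodic or ceric oxidative demethylation of 1,4-dimethoxyarenes to quinones, the addition of nucleophiles at C3 of 2-acyl-1,4-benzoquinones and the anodically triggered Michael addition of 1,3-dicarbonyl compounds to quinones; not yet shown is the closure of a 4-pyranone ring by an enol oxygen on an acylquinone made at the anode. The step needs oxidation of ring A before ring B, the benzyl ether or the enol, which the controlled potential and the 1,2,4-donor pattern secure, and it needs attack at C8a only, which the tether secures because the central carbon could close only a four-membered ring and the other quinone CH is out of reach; the large excess of water and the low enol content of a 2-alkoxy-1,3-diketone should keep the enol oxygen from trapping the ring A cation at the methoxy-bearing carbon ortho to the acyl group, and such a mixed ketal would reopen in the acidic anolyte. No stereocentre is formed, the labile one of 8 is erased, and the divided cell keeps 9 and 11 away from the cathode.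

**Step 5**
Reactants: 11 3-(benzyloxy)-7-methoxy-2-(3,4,5-trimethoxyphenyl)-4H-chromene-4,5,8-trione
Product: 10 3-(benzyloxy)-5,8-dihydroxy-7-methoxy-2-(3,4,5-trimethoxyphenyl)-4H-chromen-4-one
Conditions: Na2S2O4, EtOAc–H2O, rt, Ar
Reagents that add atoms: none
Why: Dithionite reduction of a quinone to its hydroquinone is a standard two-electron, two-proton transfer that leaves the 4-pyranone carbonyl, the aryl methyl ethers and the benzyl ether untouched.

**Step 6**
Reactants: 10 3-(benzyloxy)-5,8-dihydroxy-7-methoxy-2-(3,4,5-trimethoxyphenyl)-4H-chromen-4-one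
Product: 12 3-(benzyloxy)-5-hydroxy-7,8-dimethoxy-2-(3,4,5-trimethoxyphenyl)-4H-chromen-4-one
Conditions: MeI (1.05 equiv), K2CO3 (1.1 equiv), degassed acetone, Ar, rt to 40 °C
Reagents that add atoms: iodomethane, CI
Why: Williamson O-methylation with weak base and one equivalent of MeI should be site-selective, because the 5-OH is held in a strong hydrogen bond to the C4 carbonyl and is much less acidic and nucleophilic than the free 8-OH, as in the classical partial methylation of 5-hydroxyflavones.

**Step 7**
Reactants: 12 3-(benzyloxy)-5-hydroxy-7,8-dimethoxy-2-(3,4,5-trimethoxyphenyl)-4H-chromen-4-one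
Product: 13 3,5-dihydroxy-7,8-dimethoxy-2-(3,4,5-trimethoxyphenyl)-4H-chromen-4-one (3,5-dihydroxy-7,8,3',4',5'-pentamethoxyflavone)
Conditions: H2 (1 atm), 10% Pd/C, EtOAc–MeOH, rt
Reagents that add atoms: none
Why: Catalytic hydrogenolysis of the O3 benzyl ether releases the flavonol, the conjugated C2=C3 bond of the 4-pyranone and the aryl methyl ethers being inert at one atmosphere.

**Compound list**
1 | benzyloxyacetyl chloride | O=C(Cl)COCc1ccccc1 | starting material
2 | 2-(benzyloxy)-N-methoxy-N-methylacetamide | CON(C)C(=O)COCc1ccccc1 | intermediate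
3 | 1-bromo-2,4,5-trimethoxybenzene | COc1cc(OC)c(Br)cc1OC | starting material
4 | 2,4,5-trimethoxyphenyllithium | [Li]c1cc(OC)c(OC)cc1OC | intermediate
5 | 2-(benzyloxy)-1-(2,4,5-trimethoxyphenyl)ethan-1-one | COc1cc(OC)c(C(=O)COCc2ccccc2)cc1OC | intermediate
6 | 3,4,5-trimethoxybenzoyl chloride | COc1cc(C(Cl)=O)cc(OC)c1OC | starting material
7 | lithium (Z)-2-(benzyloxy)-1-(2,4,5-trimethoxyphenyl)ethen-1-olate | [Li+].[O-]/C(=C\OCc1ccccc1)c1cc(OC)c(OC)cc1OC | intermediate
8 | 2-(benzyloxy)-1-(2,4,5-trimethoxyphenyl)-3-(3,4,5-trimethoxyphenyl)propane-1,3-dione (racemic, labile centre) | COc1cc(OC)c(C(=O)C(OCc2ccccc2)C(=O)c2cc(OC)c(OC)c(OC)c2)cc1OC | intermediate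
9 | 2-(benzyloxy)-1-(4-methoxy-3,6-dioxocyclohexa-1,4-dien-1-yl)-3-(3,4,5-trimethoxyphenyl)propane-1,3-dione (racemic, labile centre) | COC1=CC(=O)C(C(=O)C(OCc2ccccc2)C(=O)c2cc(OC)c(OC)c(OC)c2)=CC1=O | intermediate
10 | 3-(benzyloxy)-5,8-dihydroxy-7-methoxy-2-(3,4,5-trimethoxyphenyl)-4H-chromen-4-one | COc1cc(O)c2c(oc(-c3cc(OC)c(OC)c(OC)c3)c(OCc3ccccc3)c2=O)c1O | intermediate
11 | 3-(benzyloxy)-7-methoxy-2-(3,4,5-trimethoxyphenyl)-4H-chromene-4,5,8-trione | COC1=CC(=O)C2=C(OC(=C(OCc3ccccc3)C2=O)c2cc(OC)c(OC)c(OC)c2)C1=O | intermediate
12 | 3-(benzyloxy)-5-hydroxy-7,8-dimethoxy-2-(3,4,5-trimethoxyphenyl)-4H-chromen-4-one | COc1cc(O)c2c(oc(-c3cc(OC)c(OC)c(OC)c3)c(OCc3ccccc3)c2=O)c1OC | intermediate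
13 | 3,5-dihydroxy-7,8,3',4',5'-pentamethoxyflavone | COc1cc(-c2oc3c(OC)c(OC)cc(O)c3c(=O)c2O)cc(OC)c1OC | target

**Step count**
Total steps: 7. Longest linear sequence: 7 steps (1 → 2 → 5 → 8 → 11 → 10 → 12 → 13).

**Steps most likely to fail**

Step 4.
- What may go wrong: fouling of the anode, oxidation of ring B or of the enol alongside ring A, trapping of the ring A cation by the enol oxygen at the methoxy-bearing ortho carbon, or addition of water to the acylquinone faster than ring closure.
- Principle of the fallback: it uses known chemistry only. It separates oxidation from ring closure and puts a leaving group on C8a, so no C–H position has to be oxidised. It sets out from Weinreb amide 2, with 6 as the acyl donor.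
- Ketone: commercial 1,2,3,5-tetramethoxybenzene (COc1cc(OC)c(OC)c(OC)c1) is lithiated between its 3- and 5-methoxy groups by directed ortho-metalation (n-BuLi, THF, 0 °C). This gives 2,3,4,6-tetramethoxyphenyllithium F1, which adds to 2 to give 2-(benzyloxy)-1-(2,3,4,6-tetramethoxyphenyl)ethan-1-one F2.
- Diketone: LiN(SiMe3)2 converts F2 into lithium (Z)-2-(benzyloxy)-1-(2,3,4,6-tetramethoxyphenyl)ethen-1-olate F3. C-acylation with 6 as in step 3 gives 2-(benzyloxy)-1-(2,3,4,6-tetramethoxyphenyl)-3-(3,4,5-trimethoxyphenyl)propane-1,3-dione F4.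
- Quinone: oxidative demethylation of the only para-dimethoxy pair of ring A (aryl C3 and C6) with AgO and aqueous HNO3 in dioxane gives 2-(benzyloxy)-1-(2,4-dimethoxy-3,6-dioxocyclohexa-1,4-dien-1-yl)-3-(3,4,5-trimethoxyphenyl)propane-1,3-dione F5.
- Ring closure: NaOAc in THF then lets the enol oxygen displace the methoxy group on the quinone carbon beside the acyl group by addition–elimination, the usual substitution mode of alkoxyquinones. The fallback comes back to the route at trione 11.

Step 3.
- What may go wrong: O-acylation of the ambident enolate, a second acylation, or retro-Claisen cleavage of the non-enolised diketone during work-up.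
- Fallback: it replaces acyl transfer by a carbon-only aldol addition followed by oxidation, and sets out from ketone 5. Enolate 7 is added at −78 °C to 3,4,5-trimethoxybenzaldehyde (COc1cc(C=O)cc(OC)c1OC). This gives 2-(benzyloxy)-3-hydroxy-1-(2,4,5-trimethoxyphenyl)-3-(3,4,5-trimethoxyphenyl)propan-1-one F6 as a mixture of racemic diastereomers, whose configuration is of no consequence.
- Return: Dess–Martin periodinane in CH2Cl2 oxidises the carbinol, and the fallback comes back at diketone 8.

Step 6.
- What may go wrong: air oxidation of the hydroquinone anion back to the quinone under base, or loss of site selectivity with methylation at both phenols.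
- Fallback: it gives up selective methylation in favour of exhaustive methylation and chelation-controlled demethylation, and sets out from hydroquinone 10. Excess MeI and K2CO3 in DMF at 50 °C under Ar give 3-(benzyloxy)-5,7,8-trimethoxy-2-(3,4,5-trimethoxyphenyl)-4H-chromen-4-one F7. Hydrogenolysis (H2, Pd/C) then gives 3-hydroxy-5,7,8-trimethoxy-2-(3,4,5-trimethoxyphenyl)-4H-chromen-4-one F8.
- Return: BCl3 in CH2Cl2 at −20 to 0 °C cleaves only the 5-methoxy group, which sits peri to the C4 carbonyl and is activated by boron chelation. The fallback comes back at target 13.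

**Further compounds**
F1 | step 4 | 2,3,4,6-tetramethoxyphenyllithium | [Li]c1c(OC)cc(OC)c(OC)c1OC
F2 | step 4 | 2-(benzyloxy)-1-(2,3,4,6-tetramethoxyphenyl)ethan-1-one | COc1cc(OC)c(C(=O)COCc2ccccc2)c(OC)c1OC
F3 | step 4 | lithium (Z)-2-(benzyloxy)-1-(2,3,4,6-tetramethoxyphenyl)ethen-1-olate | [Li+].[O-]/C(=C\OCc1ccccc1)c1c(OC)cc(OC)c(OC)c1OC
F4 | step 4 | 2-(benzyloxy)-1-(2,3,4,6-tetramethoxyphenyl)-3-(3,4,5-trimethoxyphenyl)propane-1,3-dione (racemic) | COc1cc(OC)c(C(=O)C(OCc2ccccc2)C(=O)c2cc(OC)c(OC)c(OC)c2)c(OC)c1OC
F5 | step 4 | 2-(benzyloxy)-1-(2,4-dimethoxy-3,6-dioxocyclohexa-1,4-dien-1-yl)-3-(3,4,5-trimethoxyphenyl)propane-1,3-dione (racemic) | COC1=CC(=O)C(C(=O)C(OCc2ccccc2)C(=O)c2cc(OC)c(OC)c(OC)c2)=C(OC)C1=O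
F6 | step 3 | 2-(benzyloxy)-3-hydroxy-1-(2,4,5-trimethoxyphenyl)-3-(3,4,5-trimethoxyphenyl)propan-1-one (mixture of racemic diastereomers) | COc1cc(OC)c(C(=O)C(OCc2ccccc2)C(O)c2cc(OC)c(OC)c(OC)c2)cc1OC
F7 | step 6 | 3-(benzyloxy)-5,7,8-trimethoxy-2-(3,4,5-trimethoxyphenyl)-4H-chromen-4-one | COc1cc(OC)c2c(oc(-c3cc(OC)c(OC)c(OC)c3)c(OCc3ccccc3)c2=O)c1OC
F8 | step 6 | 3-hydroxy-5,7,8-trimethoxy-2-(3,4,5-trimethoxyphenyl)-4H-chromen-4-one | COc1cc(OC)c2c(oc(-c3cc(OC)c(OC)c(OC)c3)c(O)c2=O)c1OC
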